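The data were computed with made-up constants, and the scatter is random.

A small charge of free catalyst, 2.2 mol% on starting material, is what I watch in this flask, which is the eta run followed so far; beta is its twin run hotter.

in all of them: starting material 0.058 M; free catalyst 2.2 mol%

| flask | second substrate | capture agent | temperature | remark | time |
|---|---|---|---|---|---|
| eta | 2 equiv | 5.8 mM | 90 °C | the very flask that is asked about, followed so far |  |
| beta | 2 equiv | 5.8 mM | 96 °C | run made earlier |  |
| flask | 2.00 equiv | 5.80 mM | 90 °C |  | 5.0 min |

- eta (time / min: target / %, starting material / %): 0.417: 15.8, 84.3; 1.00: 23.4, 75.9; 2.00: 28.2, 71.5; 5.00: 31.7, 69.3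
- beta (time / min: target / %, starting material / %): 0.417: 19.3, 81.2; 1.00: 27.6, 73.3; 2.00: 30.2, 70.5; 5.00: 31.7, 68.8

(each reading ± 0.5 percentage points)

- elm: at 5.0 min add starting material, 50.0% of the amount charged, then wait 10 min
- ash: at 5.0 min add free catalyst, 100% of the amount charged, then wait 10 min
- maple: change nothing and wait 10 min more
- larch: at 5.0 min raise the temperature by 25 K, then wait 10 min

* target, in percent of the starting material first charged, at 5.0 min
* what to do for the largest gain in target; "none" if nothing gains more than 2 percentage points (elm / ash / maple / larch / none)
* target present, in percent of the starting material first charged, after elm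
* target present, in percent of the starting material first charged, after ash

- what is added takes up no volume worth counting
- a reading or a percentage of target counts all its forms, free or not

My bench rule of thumb says that a curve flat after 5 half-lives is finished. Taking the last eta reading as the plateau, the distance to it falls from 16 percentage points at 0.417 min to 8.3 points at 1.00 min, which reads as a half-life h of 0.622 min. So 5.0 min is about 8.04 half-lives, my value for now is the reading 31.7%, and maple should gain little. Beta starts higher than eta, 19.3% against 15.8%, yet ends on the same 31.7%, so I expect larch to bring speed and no more target.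

The flat curve tempts me to name a limiting reagent, and here the rule stops working: eta still shows 69.3% of its starting material, 2.19 times the target made. The ratio I trust instead is N, the turnover number, meaning target made per free catalyst charged before the flask stops: 14.4. I reckon that the catalyst stops working after about N rounds. Elm then gains nothing, while ash buys N rounds again, 32 points more, or 63.4%. The starting material left covers that, and capture agent stands at 4.55 per catalyst charged.

The forecast gives 31.7%, ash as best, 32.3% after elm and 56% after ash, lower than my figure, and it favours “a catalyst dying per turnover”.

The flask gives 31.1%, ash as best with a gain of 44 points, 31.2% after elm and 75.0% after ash.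

    second substrate + target ⇌ idle adduct, settled at all times (K = 280 L mol⁻¹, ΔH = 36.0 kJ mol⁻¹)
    second substrate + free catalyst ⇌ catalyst intermediate B (K = 18.0 L mol⁻¹, k = 58.0 L mol⁻¹ s⁻¹, Ea = 46.0 kJ mol⁻¹, ΔH = −43.0 kJ mol⁻¹)
    catalyst intermediate B + capture agent → trapped intermediate (k = 16.0 L mol⁻¹ s⁻¹, Ea = 66.0 kJ mol⁻¹)
    free catalyst + target ⇌ idle complex, settled at all times (K = 910 L mol⁻¹, ΔH = −66.0 kJ mol⁻¹)
    starting material + free catalyst ⇌ catalyst intermediate A (K = 21.0 L mol⁻¹, k = 420 L mol⁻¹ s⁻¹, Ea = 41.0 kJ mol⁻¹, ΔH = −48.0 kJ mol⁻¹)
    catalyst intermediate A → free catalyst + target (k = 1.30 s⁻¹, Ea = 80.0 kJ mol⁻¹)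
    catalyst intermediate B → free catalyst + second product (k = 1.70 s⁻¹, Ea = 72.0 kJ mol⁻¹)
    (constants at 90 °C)

The flask stops near this N in part because catalyst intermediate A falls back to starting material and free catalyst, acting together with the path from second substrate and free catalyst to catalyst intermediate B: the run without that back reaction gives >99.9% target at 5.0 min, and the run without that path 95.9%, against 31.1%. N moves: ash yields 20.0 rounds per fresh catalyst, more than the 14.4 of the first charge. The neighbour flask charged with 0.800 equiv of second substrate reaches 26.9 rounds at 5.00 min, with 58.5% of its catalyst trapped.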